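The runs are simulated from invented constants.

1. If D lies on the way from L to E, the final D of a warmed flask hangs on two times: how fast D is made and how fast it is lost.

| flask | L | X | temperature | remark | time |
|---|---|---|---|---|---|
| red | 0.034 M | 0.80 equiv | −20 °C | run made earlier |  |
| blue | 0.075 M | 0.80 equiv | −5 °C | run made earlier |  |
| midnight | 0.050 M | 0.800 equiv | −15 °C |  | 5.0 h |
| dusk | 0.050 M | 0.800 equiv | 5 °C |  | 5.0 h |
| spring | 0.050 M | 0.800 equiv |  | at −15 °C until 2.5 h, from then on at 5 °C | 5.0 h |

| run | time / h | D / % | E / % |
|---|---|---|---|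
| red | 0.833 | 6 | 2 |
| red | 2.00 | 14 | 2 |
| red | 4.00 | 21 | 2 |
| red | 6.00 | 29 | 4 |
| blue | 0.500 | 20 | 3 |
| blue | 1.33 | 42 | 5 |
| blue | 2.50 | 51 | 15 |
| blue | 4.00 | 47 | 26 |

(scatter of a reading: 2 percentage points)

* the flask with the highest amount of D, in percent of the L charged ("all alike" if they lie within 1.5 percentage points) (midnight / dusk / spring / all alike)
* final D, as a percentage of the L charged, in midnight
* final D, as a percentage of the L charged, in dusk
* final D, as a percentage of the L charged, in spring

- a reading or a percentage of E counts all its forms, free or not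

2. Making, read as first-order growth of the fraction D + E, gives 0.0667 h⁻¹ in red and 0.477 h⁻¹ in blue. Extended logarithmically in temperature to 5 °C, that is 1.77 h⁻¹, a making time of 0.564 h.

3. Losing, read as E gained per D standing, gives 0.150 h⁻¹ late in blue. Red gives a rough 0.0460 h⁻¹, since its last E stands close to the scatter. Red and blue differ in L as well as in temperature, so this extension carries both differences. Extended the same way, that is 0.329 h⁻¹, a losing time of 3.04 h.

4. The warm selectivity factor ρ, losing time over making time, is 5.39. For two steps in a row, D's ceiling is ρ raised to minus one over (ρ minus one): 68.1%, reached 1.17 h after warming.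

5. Spring's warm leg of 2.50 h is shorter than dusk's 5.0 h, and both outlast that peak. This reckoning gives dusk 23.7%. With a reckoned 72.5% of L left at the change, spring gets 51.2%.

6. The forecast differs. It puts midnight highest, at 41%, with dusk 16% and spring 29%, and warns: “the warm value is a long extrapolation”.

7. The flasks give spring highest: midnight 39.6%, dusk 45.0%, spring 56.7%.

    L → D (k = 5.00 × 10⁻⁴ s⁻¹, Ea = 79.0 kJ mol⁻¹)
    X + D → E (k = 0.00190 M⁻¹ s⁻¹, Ea = 47.0 kJ mol⁻¹)
    L + E ⇌ Z, settled at all times (K = 570 M⁻¹, ΔH = −51.0 kJ mol⁻¹)
    (constants at 5 °C)

Dusk ends at 45.0% because of the time allowed together with the falling level of X: with the limit on time taken away, left to 50.0 h, it ends at 20.5%, and with the fall of X taken away, X held at its charge, at 28.2%. The time allowed is likewise a part of midnight's 39.6%: with that limit taken away, left to 50.0 h, midnight ends at 21.4%. At fixed equivalents X scales with L, and the scheme's loss of D runs with X, so ρ scales inversely with L: a neighbour flask, spring at 0.020 M of L, has ρ of 13.5 and a ceiling of 81.2%, and it ends with D at 78.1%.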